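**Plan**

- The first cut is the bond between the lactone α-carbon and the CH2 on C5 of the dihydrobenzofuran (enolate alkylation), which gives a benzylic bromide and a 4-substituted butyrolactone.
- In the dihydrobenzofuran, C3 carries a bond to the ring-B carbon C3a and an exocyclic CH2OH. Cutting C3–C3a and CH2–O turns these into the inner and terminal carbons of a vinyl group on the C2 ether carbon, with iodine on C3a ortho to O1. This ortho-iodoaryl 1-arylallyl ether is what permits a 5-exo aryl radical closure with oxygen capture.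
- The ether bond C2–O1 is cut next (iridium-catalysed allylic etherification of 5-iodovanillin with a cinnamyl carbonate from ferulic acid). The lactone piece is cut at the carbinol C–C bond (imide anti-aldol with O-benzylvanillin) and at the ring C–O bond.
- Forward: carbonate, chiral aryl allyl ether, dihydrofuran ring, benzylic bromide; separately aldol, then the butyrolactone ring; the two pieces are joined at the lactone α-carbon and the four protecting groups are removed.
- Stereochemistry: C2 from the chiral iridium catalyst; C3 from C2 in the radical closure (trans); lactone C4 and the carbinol carbon from the oxazolidinone-controlled anti-aldol; lactone C3 from alkylation anti to the C4 substituent.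

Key step: step 5

Assumption: both antipodes of the phosphoramidite ligand and of 4-benzyl-1,3-oxazolidin-2-one are purchasable, and the antipodes named in steps 4 and 10 are those that the accepted models (ligand-controlled attack on the allyl–iridium complex; aldehyde approach to the magnesium-chelated Z-enolate on the face away from the benzyl group) assign to the drawn products.

**Route**

Step 1
Reactants: 1 ferulic acid
Product: 2 benzyl (E)-3-[4-(benzyloxy)-3-methoxyphenyl]prop-2-enoate
Conditions: BnBr (2.4 equiv), K2CO3 (3 equiv), DMF, 60 °C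
Reagents that add atoms: benzyl bromide, BrCc1ccccc1
Why: Williamson-type O-alkylation, in which carbonate deprotonates both the carboxylic acid and the phenol and each anion displaces bromide from benzyl bromide.

Step 2
Reactants: 2 benzyl (E)-3-[4-(benzyloxy)-3-methoxyphenyl]prop-2-enoate
Product: 3 (E)-3-[4-(benzyloxy)-3-methoxyphenyl]prop-2-en-1-ol
Conditions: i-Bu2AlH (2.6 equiv), CH2Cl2, −78 → 0 °C; aqueous KNaC4H4O6 work-up
Reagents that add atoms: none
Why: 1,2-reduction of a cinnamate ester by the aluminium hydride should give the allylic alcohol without touching the alkene or the aryl benzyl ether.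

Step 3
Reactants: 3 (E)-3-[4-(benzyloxy)-3-methoxyphenyl]prop-2-en-1-ol
Product: 4 (E)-3-[4-(benzyloxy)-3-methoxyphenyl]prop-2-en-1-yl methyl carbonate
Conditions: ClCO2Me, pyridine, CH2Cl2, 0 °C
Reagents that add atoms: methyl chloroformate, COC(=O)Cl
Why: acylation of the primary allylic alcohol installs the carbonate leaving group that the allyl–iridium chemistry of the next step requires.

Step 4
Reactants: 4 (E)-3-[4-(benzyloxy)-3-methoxyphenyl]prop-2-en-1-yl methyl carbonate; 5 5-iodovanillin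
Product: 7 4-{[(1S)-1-[4-(benzyloxy)-3-methoxyphenyl]prop-2-en-1-yl]oxy}-3-iodo-5-methoxybenzaldehyde, via sodium aryloxide 6 (not isolated)
Conditions: 5 (1.5 equiv), NaH, THF, 0 °C; then 4, [Ir(cod)Cl]2 (2 mol %), (Sa,Sc,Sc)-O,O'-(1,1'-binaphthyl-2,2'-diyl)-N,N-bis(1-phenylethyl)phosphoramidite (4 mol %, pre-activated with n-PrNH2), THF, 25–40 °C; chromatography on Et3N-treated silica
Reagents that add atoms: none
Why: iridium-catalysed asymmetric allylic etherification, in which the carbonate ionises to an allyl–iridium complex of the cyclometalated phosphoramidite and the aryloxide attacks the aryl-bearing terminus on the face fixed by the ligand, setting the S ether carbon (the later C2) in the branched product.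

Step 5
Reactants: 7 4-{[(1S)-1-[4-(benzyloxy)-3-methoxyphenyl]prop-2-en-1-yl]oxy}-3-iodo-5-methoxybenzaldehyde
Product: 9 (2S,3R)-2-[4-(benzyloxy)-3-methoxyphenyl]-3-(hydroxymethyl)-7-methoxy-2,3-dihydro-1-benzofuran-5-carbaldehyde, via hydroperoxide 8 (not isolated)
Conditions: Bu3SnH (1.5 equiv, syringe pump, 8 h), Et3B (0.2 equiv, in portions), slow stream of dry air, toluene (0.01 M), 0 °C → rt; then PPh3 (1.5 equiv), rt
Reagents that add atoms: dioxygen, O=O
Why: Ethyl radicals from Et3B and O2 start a chain in which Bu3Sn• abstracts iodine from C3a of ring B; the aryl radical adds to the inner vinyl carbon, forming C3–C3a and closing the dihydrofuran ring in the 5-exo-trig mode, and the primary CH2 radical is captured by O2 to a peroxyl radical that takes hydrogen from Bu3SnH, giving hydroperoxide 8 and the chain carrier, after which PPh3 reduces the O–O bond. The closest known reaction type is the aerobic, tin hydride-mediated oxygenative cyclisation of ortho-iodophenyl allyl ethers to 3-(hydroxymethyl)-2,3-dihydrobenzofurans. The new stereocentre C3 is controlled by C2: in the envelope-like transition state the aryl group on C2 lies pseudo-equatorial, away from the terminal CH2 of the alkene, so the CH2O group should end trans to it (2S,3R). The step needs ring closure to outrun capture of the aryl radical and oxygen capture to outrun reduction of the primary radical; the first is secured by the very fast 5-exo closure of an ortho-allyloxyaryl radical and the second by the low stationary stannane concentration kept by slow addition. Only the C–I bond is homolysed, and the Sn–H bond is a far better hydrogen donor to peroxyl radicals than the formyl C–H, so the aldehyde should survive; any cis isomer would be removed by chromatography.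

Step 6
Reactants: 9 (2S,3R)-2-[4-(benzyloxy)-3-methoxyphenyl]-3-(hydroxymethyl)-7-methoxy-2,3-dihydro-1-benzofuran-5-carbaldehyde
Product: 10 (2S,3R)-2-[4-(benzyloxy)-3-methoxyphenyl]-3-{[(tert-butyldimethylsilyl)oxy]methyl}-7-methoxy-2,3-dihydro-1-benzofuran-5-carbaldehyde
Conditions: t-BuMe2SiCl, imidazole, DMF, rt
Reagents that add atoms: tert-butyldimethylsilyl chloride, CC(C)(C)[Si](C)(C)Cl
Why: imidazole-promoted silylation of the unhindered primary alcohol protects it from the bromination and enolate steps that follow.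

Step 7
Reactants: 10 (2S,3R)-2-[4-(benzyloxy)-3-methoxyphenyl]-3-{[(tert-butyldimethylsilyl)oxy]methyl}-7-methoxy-2,3-dihydro-1-benzofuran-5-carbaldehyde
Product: 11 [(2S,3R)-2-[4-(benzyloxy)-3-methoxyphenyl]-3-{[(tert-butyldimethylsilyl)oxy]methyl}-7-methoxy-2,3-dihydro-1-benzofuran-5-yl]methanol
Conditions: NaBH4, MeOH/THF, 0 °C
Reagents that add atoms: none
Why: borohydride reduction of the aromatic aldehyde gives the benzylic alcohol and leaves the silyl ether and the aryl ethers untouched.

Step 8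
Reactants: 11 [(2S,3R)-2-[4-(benzyloxy)-3-methoxyphenyl]-3-{[(tert-butyldimethylsilyl)oxy]methyl}-7-methoxy-2,3-dihydro-1-benzofuran-5-yl]methanol
Product: 12 {[(2S,3R)-2-[4-(benzyloxy)-3-methoxyphenyl]-5-(bromomethyl)-7-methoxy-2,3-dihydro-1-benzofuran-3-yl]methoxy}(tert-butyl)dimethylsilane
Conditions: CBr4, PPh3, CH2Cl2, 0 °C; short silica plug, used at once
Reagents that add atoms: carbon tetrabromide, BrC(Br)(Br)Br
Why: the Appel reaction converts the benzylic alcohol into the bromide under neutral conditions, which the silyl ether and the benzylic C2–O1 bond should tolerate.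

Step 9
Reactants: 13 4-tert-butoxy-4-oxobutanoic acid; 14 (4R)-4-benzyl-1,3-oxazolidin-2-one
Product: 16 tert-butyl 4-[(4R)-4-benzyl-2-oxo-1,3-oxazolidin-3-yl]-4-oxobutanoate, via mixed pivalic anhydride 15 (not isolated)
Conditions: t-BuCOCl, Et3N, THF, −20 °C; then 14, LiCl, −20 °C → rt
Reagents that add atoms: none
Why: N-acylation of the oxazolidinone through the mixed anhydride, with LiCl and Et3N as activators, engages only the free acid end of the succinic half-ester.

Step 10
Reactants: 16 tert-butyl 4-[(4R)-4-benzyl-2-oxo-1,3-oxazolidin-3-yl]-4-oxobutanoate; 17 4-(benzyloxy)-3-methoxybenzaldehyde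
Product: 19 tert-butyl (3S,4R)-3-{[(4R)-4-benzyl-2-oxo-1,3-oxazolidin-3-yl]carbonyl}-4-[4-(benzyloxy)-3-methoxyphenyl]-4-hydroxybutanoate, via trimethylsilyl ether 18 (not isolated)
Conditions: MgCl2 (20 mol %), Et3N (2 equiv), Me3SiCl (1.5 equiv), EtOAc, rt; then pyridinium p-toluenesulfonate (cat.), MeOH, rt
Reagents that add atoms: none
Why: magnesium-catalysed direct anti-aldol of an N-acyloxazolidinone, in which soft enolisation gives the chelated Z-enolate that meets the aldehyde through a boat-like transition state on the face away from the auxiliary benzyl group, setting C3 (S) and the carbinol C4 (R) in the anti relation while Me3SiCl traps the aldolate and so prevents retro-aldol and attack on the tert-butyl ester.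

Step 11
Reactants: 19 tert-butyl (3S,4R)-3-{[(4R)-4-benzyl-2-oxo-1,3-oxazolidin-3-yl]carbonyl}-4-[4-(benzyloxy)-3-methoxyphenyl]-4-hydroxybutanoate
Product: 20 tert-butyl (3S,4R)-3-{[(4R)-4-benzyl-2-oxo-1,3-oxazolidin-3-yl]carbonyl}-4-[4-(benzyloxy)-3-methoxyphenyl]-4-[(tert-butyldimethylsilyl)oxy]butanoate
Conditions: t-BuMe2SiOTf, 2,6-lutidine, CH2Cl2, −78 → −20 °C
Reagents that add atoms: tert-butyldimethylsilyl triflate, CC(C)(C)[Si](C)(C)OS(=O)(=O)C(F)(F)F
Why: silyl triflate with a hindered base silylates the hindered secondary benzylic alcohol at low temperature, so that this oxygen cannot later close a lactone on the ester.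

Step 12
Reactants: 20 tert-butyl (3S,4R)-3-{[(4R)-4-benzyl-2-oxo-1,3-oxazolidin-3-yl]carbonyl}-4-[4-(benzyloxy)-3-methoxyphenyl]-4-[(tert-butyldimethylsilyl)oxy]butanoate
Product: 21 tert-butyl (3R,4R)-4-[4-(benzyloxy)-3-methoxyphenyl]-4-[(tert-butyldimethylsilyl)oxy]-3-(hydroxymethyl)butanoate
Conditions: LiBH4, MeOH (2 equiv), THF, 0 °C
Reagents that add atoms: none
Why: reductive removal of the auxiliary, in which borohydride attacks the exocyclic imide carbonyl and leaves the tert-butyl ester and the silyl ether intact at 0 °C (the descriptor at C3 changes by priority only).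

Step 13
Reactants: 21 tert-butyl (3R,4R)-4-[4-(benzyloxy)-3-methoxyphenyl]-4-[(tert-butyldimethylsilyl)oxy]-3-(hydroxymethyl)butanoate
Product: 22 (4R)-4-[(R)-[4-(benzyloxy)-3-methoxyphenyl][(tert-butyldimethylsilyl)oxy]methyl]oxolan-2-one
Conditions: p-TsOH·H2O (5 mol %), CH2Cl2, rt
Reagents that add atoms: none
Why: acid-catalysed lactonisation (5-exo-trig transesterification) by the primary alcohol with loss of tert-butanol can give only the wanted lactone because the benzylic oxygen is silylated, and catalytic acid in a non-nucleophilic solvent should spare the benzylic silyl ether.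

Step 14
Reactants: 22 (4R)-4-[(R)-[4-(benzyloxy)-3-methoxyphenyl][(tert-butyldimethylsilyl)oxy]methyl]oxolan-2-one; 12 {[(2S,3R)-2-[4-(benzyloxy)-3-methoxyphenyl]-5-(bromomethyl)-7-methoxy-2,3-dihydro-1-benzofuran-3-yl]methoxy}(tert-butyl)dimethylsilane
Product: 24 (3R,4R)-3-{[(2S,3R)-2-[4-(benzyloxy)-3-methoxyphenyl]-3-{[(tert-butyldimethylsilyl)oxy]methyl}-7-methoxy-2,3-dihydro-1-benzofuran-5-yl]methyl}-4-[(R)-[4-(benzyloxy)-3-methoxyphenyl][(tert-butyldimethylsilyl)oxy]methyl]oxolan-2-one, via lithium enolate 23 (not isolated)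
Conditions: LiN(SiMe3)2, THF, −78 °C; then 12, DMPU, −78 → −30 °C
Reagents that add atoms: none
Why: alkylation of a 4-substituted butyrolactone enolate, in which the benzylic bromide approaches the face anti to the bulky C4 substituent and so sets lactone C3 (R) in the trans relation.

Step 15
Reactants: 24 (3R,4R)-3-{[(2S,3R)-2-[4-(benzyloxy)-3-methoxyphenyl]-3-{[(tert-butyldimethylsilyl)oxy]methyl}-7-methoxy-2,3-dihydro-1-benzofuran-5-yl]methyl}-4-[(R)-[4-(benzyloxy)-3-methoxyphenyl][(tert-butyldimethylsilyl)oxy]methyl]oxolan-2-one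
Product: 25 (3R,4R)-3-{[(2S,3R)-3-{[(tert-butyldimethylsilyl)oxy]methyl}-2-(4-hydroxy-3-methoxyphenyl)-7-methoxy-2,3-dihydro-1-benzofuran-5-yl]methyl}-4-[(R)-[(tert-butyldimethylsilyl)oxy](4-hydroxy-3-methoxyphenyl)methyl]oxolan-2-one
Conditions: H2 (1 atm), 10% Pd/C, EtOAc, rt, stopped at full conversion
Reagents that add atoms: none
Why: hydrogenolysis of the two aryl benzyl ethers in neutral ethyl acetate should be much faster than cleavage of the silylated benzylic C–O bond or of the cyclic benzylic ether C2–O1.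

Step 16
Reactants: 25 (3R,4R)-3-{[(2S,3R)-3-{[(tert-butyldimethylsilyl)oxy]methyl}-2-(4-hydroxy-3-methoxyphenyl)-7-methoxy-2,3-dihydro-1-benzofuran-5-yl]methyl}-4-[(R)-[(tert-butyldimethylsilyl)oxy](4-hydroxy-3-methoxyphenyl)methyl]oxolan-2-one
Product: 26 (3R,4R)-4-[(R)-hydroxy(4-hydroxy-3-methoxyphenyl)methyl]-3-{[(2S,3R)-2-(4-hydroxy-3-methoxyphenyl)-3-(hydroxymethyl)-7-methoxy-2,3-dihydro-1-benzofuran-5-yl]methyl}oxolan-2-one
Conditions: Bu4NF, AcOH (1:1, excess), THF, 0 °C → rt
Reagents that add atoms: none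
Why: fluoride desilylation buffered with acetic acid removes both silyl ethers without forming phenoxide or alkoxide, so translactonisation and quinone-methide chemistry at the para-hydroxybenzylic carbinol should be avoided and no stereocentre is touched.

**Compound list**

1 | ferulic acid, (E)-3-(4-hydroxy-3-methoxyphenyl)prop-2-enoic acid | COc1cc(/C=C/C(=O)O)ccc1O | starting material
2 | benzyl (E)-3-[4-(benzyloxy)-3-methoxyphenyl]prop-2-enoate | COc1cc(/C=C/C(=O)OCc2ccccc2)ccc1OCc1ccccc1 | intermediate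
3 | (E)-3-[4-(benzyloxy)-3-methoxyphenyl]prop-2-en-1-ol | COc1cc(/C=C/CO)ccc1OCc1ccccc1 | intermediate
4 | (E)-3-[4-(benzyloxy)-3-methoxyphenyl]prop-2-en-1-yl methyl carbonate | COC(=O)OC/C=C/c1ccc(OCc2ccccc2)c(OC)c1 | intermediate
5 | 5-iodovanillin, 4-hydroxy-3-iodo-5-methoxybenzaldehyde | COc1cc(C=O)cc(I)c1O | starting material
6 | sodium 4-formyl-2-iodo-6-methoxyphenolate | COc1cc(C=O)cc(I)c1[O-].[Na+] | intermediate (not isolated)
7 | 4-{[(1S)-1-[4-(benzyloxy)-3-methoxyphenyl]prop-2-en-1-yl]oxy}-3-iodo-5-methoxybenzaldehyde | COc1cc([C@H](C=C)Oc2c(OC)cc(C=O)cc2I)ccc1OCc1ccccc1 | intermediate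
8 | (2S,3R)-2-[4-(benzyloxy)-3-methoxyphenyl]-3-(hydroperoxymethyl)-7-methoxy-2,3-dihydro-1-benzofuran-5-carbaldehyde | COc1cc([C@H]2Oc3c(OC)cc(C=O)cc3[C@@H]2COO)ccc1OCc1ccccc1 | intermediate (not isolated)
9 | (2S,3R)-2-[4-(benzyloxy)-3-methoxyphenyl]-3-(hydroxymethyl)-7-methoxy-2,3-dihydro-1-benzofuran-5-carbaldehyde | COc1cc([C@H]2Oc3c(OC)cc(C=O)cc3[C@@H]2CO)ccc1OCc1ccccc1 | intermediate
10 | (2S,3R)-2-[4-(benzyloxy)-3-methoxyphenyl]-3-{[(tert-butyldimethylsilyl)oxy]methyl}-7-methoxy-2,3-dihydro-1-benzofuran-5-carbaldehyde | COc1cc([C@H]2Oc3c(OC)cc(C=O)cc3[C@@H]2CO[Si](C)(C)C(C)(C)C)ccc1OCc1ccccc1 | intermediate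
11 | [(2S,3R)-2-[4-(benzyloxy)-3-methoxyphenyl]-3-{[(tert-butyldimethylsilyl)oxy]methyl}-7-methoxy-2,3-dihydro-1-benzofuran-5-yl]methanol | COc1cc([C@H]2Oc3c(OC)cc(CO)cc3[C@@H]2CO[Si](C)(C)C(C)(C)C)ccc1OCc1ccccc1 | intermediate
12 | {[(2S,3R)-2-[4-(benzyloxy)-3-methoxyphenyl]-5-(bromomethyl)-7-methoxy-2,3-dihydro-1-benzofuran-3-yl]methoxy}(tert-butyl)dimethylsilane | COc1cc([C@H]2Oc3c(OC)cc(CBr)cc3[C@@H]2CO[Si](C)(C)C(C)(C)C)ccc1OCc1ccccc1 | intermediate
13 | 4-tert-butoxy-4-oxobutanoic acid | CC(C)(C)OC(=O)CCC(=O)O | starting material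
14 | (4R)-4-benzyl-1,3-oxazolidin-2-one | O=C1N[C@H](Cc2ccccc2)CO1 | starting material
15 | 4-tert-butoxy-4-oxobutanoic pivalic anhydride | CC(C)(C)OC(=O)CCC(=O)OC(=O)C(C)(C)C | intermediate (not isolated)
16 | tert-butyl 4-[(4R)-4-benzyl-2-oxo-1,3-oxazolidin-3-yl]-4-oxobutanoate | CC(C)(C)OC(=O)CCC(=O)N1C(=O)OC[C@H]1Cc1ccccc1 | intermediate
17 | 4-(benzyloxy)-3-methoxybenzaldehyde (O-benzylvanillin) | COc1cc(C=O)ccc1OCc1ccccc1 | starting material
18 | tert-butyl (3S,4R)-3-{[(4R)-4-benzyl-2-oxo-1,3-oxazolidin-3-yl]carbonyl}-4-[4-(benzyloxy)-3-methoxyphenyl]-4-[(trimethylsilyl)oxy]butanoate | CC(C)(C)OC(=O)C[C@H](C(=O)N1C(=O)OC[C@H]1Cc1ccccc1)[C@@H](O[Si](C)(C)C)c1ccc(OCc2ccccc2)c(OC)c1 | intermediate (not isolated)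
19 | tert-butyl (3S,4R)-3-{[(4R)-4-benzyl-2-oxo-1,3-oxazolidin-3-yl]carbonyl}-4-[4-(benzyloxy)-3-methoxyphenyl]-4-hydroxybutanoate | CC(C)(C)OC(=O)C[C@H](C(=O)N1C(=O)OC[C@H]1Cc1ccccc1)[C@@H](O)c1ccc(OCc2ccccc2)c(OC)c1 | intermediate
20 | tert-butyl (3S,4R)-3-{[(4R)-4-benzyl-2-oxo-1,3-oxazolidin-3-yl]carbonyl}-4-[4-(benzyloxy)-3-methoxyphenyl]-4-[(tert-butyldimethylsilyl)oxy]butanoate | CC(C)(C)OC(=O)C[C@H](C(=O)N1C(=O)OC[C@H]1Cc1ccccc1)[C@@H](O[Si](C)(C)C(C)(C)C)c1ccc(OCc2ccccc2)c(OC)c1 | intermediate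
21 | tert-butyl (3R,4R)-4-[4-(benzyloxy)-3-methoxyphenyl]-4-[(tert-butyldimethylsilyl)oxy]-3-(hydroxymethyl)butanoate | CC(C)(C)OC(=O)C[C@H](CO)[C@@H](O[Si](C)(C)C(C)(C)C)c1ccc(OCc2ccccc2)c(OC)c1 | intermediate
22 | (4R)-4-[(R)-[4-(benzyloxy)-3-methoxyphenyl][(tert-butyldimethylsilyl)oxy]methyl]oxolan-2-one | O=C1C[C@H](CO1)[C@@H](O[Si](C)(C)C(C)(C)C)c1ccc(OCc2ccccc2)c(OC)c1 | intermediate
23 | lithium enolate of 22, lithium (3R)-3-[(R)-[4-(benzyloxy)-3-methoxyphenyl][(tert-butyldimethylsilyl)oxy]methyl]-2,3-dihydrofuran-5-olate | [Li+].[O-]C1=C[C@H](CO1)[C@@H](O[Si](C)(C)C(C)(C)C)c1ccc(OCc2ccccc2)c(OC)c1 | intermediate (not isolated)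
24 | (3R,4R)-3-{[(2S,3R)-2-[4-(benzyloxy)-3-methoxyphenyl]-3-{[(tert-butyldimethylsilyl)oxy]methyl}-7-methoxy-2,3-dihydro-1-benzofuran-5-yl]methyl}-4-[(R)-[4-(benzyloxy)-3-methoxyphenyl][(tert-butyldimethylsilyl)oxy]methyl]oxolan-2-one | COc1cc([C@H]2Oc3c(OC)cc(C[C@H]4C(=O)OC[C@@H]4[C@@H](O[Si](C)(C)C(C)(C)C)c4ccc(OCc5ccccc5)c(OC)c4)cc3[C@@H]2CO[Si](C)(C)C(C)(C)C)ccc1OCc1ccccc1 | intermediate
25 | (3R,4R)-3-{[(2S,3R)-3-{[(tert-butyldimethylsilyl)oxy]methyl}-2-(4-hydroxy-3-methoxyphenyl)-7-methoxy-2,3-dihydro-1-benzofuran-5-yl]methyl}-4-[(R)-[(tert-butyldimethylsilyl)oxy](4-hydroxy-3-methoxyphenyl)methyl]oxolan-2-one | COc1cc([C@H]2Oc3c(OC)cc(C[C@H]4C(=O)OC[C@@H]4[C@@H](O[Si](C)(C)C(C)(C)C)c4ccc(O)c(OC)c4)cc3[C@@H]2CO[Si](C)(C)C(C)(C)C)ccc1O | intermediate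
26 | (3R,4R)-4-[(R)-hydroxy(4-hydroxy-3-methoxyphenyl)methyl]-3-{[(2S,3R)-2-(4-hydroxy-3-methoxyphenyl)-3-(hydroxymethyl)-7-methoxy-2,3-dihydro-1-benzofuran-5-yl]methyl}oxolan-2-one | COc1cc([C@H]2Oc3c(OC)cc(C[C@H]4C(=O)OC[C@@H]4[C@@H](O)c4ccc(O)c(OC)c4)cc3[C@@H]2CO)ccc1O | target

**Step count and risks**

Total: 16 steps. Longest linear sequence: 11 steps (steps 1–8, then 14–16, from ferulic acid); the lactone branch (steps 9–13) joins at step 14.

Steps most likely to fail:

1. Step 4. The aryloxide is flanked by iodine and methoxy and is weakly nucleophilic, so attack on the allyl–iridium complex may be slow. The branched ether also holds a good aryloxide leaving group on an electron-rich benzylic carbon, so it may re-ionise, which would erode the enantiomeric purity and leak material to the linear ether. The fallback makes the stereocentre by resolution and transfers it in the C–O bond formation; it sets out from 17 and 5 and returns at 7. CH2=CHMgBr adds to 17 to give racemic 1-[4-(benzyloxy)-3-methoxyphenyl]prop-2-en-1-ol F1. Acylation with vinyl acetate over immobilised Candida antarctica lipase B should consume the R enantiomer and leave (1S)-1-[4-(benzyloxy)-3-methoxyphenyl]prop-2-en-1-ol F2. ClCO2Me and pyridine then give (1S)-1-[4-(benzyloxy)-3-methoxyphenyl]prop-2-en-1-yl methyl carbonate F3. Rhodium-catalysed allylic etherification (RhCl(PPh3)3, P(OMe)3, THF) with the copper aryloxide made from 5, LiN(SiMe3)2 and CuI (copper monoiodide) is expected to proceed with net retention at the branched carbon and give 7.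

2. Step 5. Hydrogen transfer from the stannane to the cyclised primary radical may compete with oxygen capture and give the 3-methyl compound. The trans selectivity of ring closure may be incomplete, and the formyl group may be oxidised under the aerobic chain. The fallback places the oxygen precursor on the alkene before cyclisation, so that no oxygen is needed; it sets out from 7 and returns at 9. Cross-metathesis of 7 with vinylboronic acid pinacol ester (second-generation Grubbs catalyst, CH2Cl2, 40 °C) should give 4-{[(1S,2E)-1-[4-(benzyloxy)-3-methoxyphenyl]-3-(4,4,5,5-tetramethyl-1,3,2-dioxaborolan-2-yl)prop-2-en-1-yl]oxy}-3-iodo-5-methoxybenzaldehyde F4. Reductive 5-exo aryl radical cyclisation (Bu3SnH, azobisisobutyronitrile, degassed toluene, 80 °C) passes through a boron-stabilised radical and should give (2S,3S)-2-[4-(benzyloxy)-3-methoxyphenyl]-7-methoxy-3-[(4,4,5,5-tetramethyl-1,3,2-dioxaborolan-2-yl)methyl]-2,3-dihydro-1-benzofuran-5-carbaldehyde F5. Oxidation of the C–B bond with NaBO3·4H2O in THF/H2O then gives 9.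

3. Step 10. With a succinate-type acyl chain and an electron-rich aldehyde, the anti selectivity or the facial control of the magnesium-catalysed aldol may be insufficient, and retro-aldol may set in on desilylation. The fallback replaces the auxiliary by enamine catalysis and bypasses steps 9–13; it sets out from 17 and returns at 22. Cross-aldol of methyl 4-oxobutanoate (donor, slow addition) with 17 under L-proline catalysis (DMF, 4 °C) should give methyl (3S,4R)-4-[4-(benzyloxy)-3-methoxyphenyl]-3-formyl-4-hydroxybutanoate F6. NaBH4 (MeOH, 0 °C) reduces the formyl group and the primary alkoxide closes on the methyl ester to give (4R)-4-[(R)-[4-(benzyloxy)-3-methoxyphenyl](hydroxy)methyl]oxolan-2-one F7. Silylation with t-BuMe2SiOTf and 2,6-lutidine gives 22.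

**Further compounds**

F1 | step 4 | racemic 1-[4-(benzyloxy)-3-methoxyphenyl]prop-2-en-1-ol | COc1cc(C(O)C=C)ccc1OCc1ccccc1
F2 | step 4 | (1S)-1-[4-(benzyloxy)-3-methoxyphenyl]prop-2-en-1-ol | COc1cc([C@H](C=C)O)ccc1OCc1ccccc1
F3 | step 4 | (1S)-1-[4-(benzyloxy)-3-methoxyphenyl]prop-2-en-1-yl methyl carbonate | COc1cc([C@H](C=C)OC(=O)OC)ccc1OCc1ccccc1
F4 | step 5 | 4-{[(1S,2E)-1-[4-(benzyloxy)-3-methoxyphenyl]-3-(4,4,5,5-tetramethyl-1,3,2-dioxaborolan-2-yl)prop-2-en-1-yl]oxy}-3-iodo-5-methoxybenzaldehyde | COc1cc([C@H](/C=C/B2OC(C)(C)C(C)(C)O2)Oc2c(OC)cc(C=O)cc2I)ccc1OCc1ccccc1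
F5 | step 5 | (2S,3S)-2-[4-(benzyloxy)-3-methoxyphenyl]-7-methoxy-3-[(4,4,5,5-tetramethyl-1,3,2-dioxaborolan-2-yl)methyl]-2,3-dihydro-1-benzofuran-5-carbaldehyde | COc1cc([C@H]2Oc3c(OC)cc(C=O)cc3[C@@H]2CB2OC(C)(C)C(C)(C)O2)ccc1OCc1ccccc1
F6 | step 10 | methyl (3S,4R)-4-[4-(benzyloxy)-3-methoxyphenyl]-3-formyl-4-hydroxybutanoate | COC(=O)C[C@H](C=O)[C@@H](O)c1ccc(OCc2ccccc2)c(OC)c1
F7 | step 10 | (4R)-4-[(R)-[4-(benzyloxy)-3-methoxyphenyl](hydroxy)methyl]oxolan-2-one | O=C1C[C@H](CO1)[C@@H](O)c1ccc(OCc2ccccc2)c(OC)c1
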